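Ring C of the flavanone is cut across C3–C4 and O1–C2. O1, C8a, C4a and C4 form an oxa-diene (an ortho-quinone methide carried by ring A); C2 and C3 come from a ring B styrene. The C7 methoxy group, para to C4a, stabilises the cationic methide, and the methide carbon carries a methoxy group so that C4 arrives at ketone oxidation level. One acid-catalysed, enantioselective oxa-[4+2] step therefore closes ring C, makes both skeletal bonds and sets C2. Its precursor is a 2-hydroxybenzaldehyde dimethyl acetal bearing the C7 methoxy group and the silyl-protected (E)-4-hydroxy-3-methylbut-2-enyl chain, which meets 3,4-bis(silyloxy)styrene. Exchange of OMe for OH, oxidation and desilylation finish the synthesis.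

Key step: step 9

Assumption: which antipode of the phosphoric acid leads to 2S cannot be predicted for this substrate class; the one that proves to do so is taken in step 9. Flavanone numbering (O1, C2–C4, C4a, C5–C8, C8a) is used throughout.

Step 1
Reactants: 1 2-hydroxy-4-methoxybenzaldehyde; 2 2-methylbut-3-yn-2-ol
Product: 4 4-methoxy-2-[(2-methylbut-3-yn-2-yl)oxy]benzaldehyde, via trifluoroacetate 3 (not isolated)
Conditions: 2, (CF3CO)2O, DBU, MeCN, −5 °C; then 1, DBU, CuCl2·2H2O (1 mol%), MeCN, 0 °C → rt
Reagents that add atoms: none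
Why: Copper-catalysed O-propargylation (substitution of the in-flask tertiary propargylic trifluoroacetate 3 by the DBU phenoxide through a copper-stabilised propargyl cation) is the standard entry to aryl 1,1-dimethylpropargyl ethers and works on electron-poor, hydrogen-bonded phenols without touching the aldehyde.

Step 2
Reactants: 4 4-methoxy-2-[(2-methylbut-3-yn-2-yl)oxy]benzaldehyde
Product: 5 4-methoxy-2-[(2-methylbut-3-en-2-yl)oxy]benzaldehyde
Conditions: H2 (1 atm), Pd/CaCO3 poisoned with Pb(OAc)2 (Lindlar-type), quinoline, EtOAc, rt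
Reagents that add atoms: none
Why: Lindlar semi-hydrogenation: the poisoned palladium surface takes the terminal alkyne to the alkene and stops, leaving the aryl aldehyde and the tertiary allylic C–O bond intact, which is needed because the alkyne itself would cyclise to a chromene on heating.

Step 3
Reactants: 5 4-methoxy-2-[(2-methylbut-3-en-2-yl)oxy]benzaldehyde
Product: 7 2-hydroxy-4-methoxy-3-(3-methylbut-2-en-1-yl)benzaldehyde, via ortho-dienone 6 (not isolated)
Conditions: PhNEt2, 130 °C
Reagents that add atoms: none
Why: Aromatic Claisen rearrangement: a [3,3] shift delivers the allyl unit with inversion to the only hydrogen-bearing ortho carbon (between the two oxygens), and dienone 6 tautomerises irreversibly to the chelated phenol, so the 1,1-dimethylallyl ether becomes the 3-methylbut-2-enyl C-substituent.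

Step 4
Reactants: 7 2-hydroxy-4-methoxy-3-(3-methylbut-2-en-1-yl)benzaldehyde
Product: 8 2-hydroxy-3-[(2E)-4-hydroxy-3-methylbut-2-en-1-yl]-4-methoxybenzaldehyde
Conditions: SeO2 (0.5 equiv), t-BuOOH (70% aq., 3 equiv), salicylic acid (0.1 equiv), CH2Cl2, 0 °C → rt
Reagents that add atoms: tert-butyl hydroperoxide, CC(C)(C)OO (terminal oxygen source); selenium dioxide, O=[Se]=O (transfers the oxygen and is regenerated)
Why: Riley allylic oxidation (ene reaction followed by [2,3]-sigmatropic shift) goes to the more substituted alkene terminus and there to the methyl group trans to the chain, which fixes the E geometry of the new allylic alcohol, while the phenol is held in its hydrogen bond to the aldehyde and the catalytic, room-temperature variant limits over-oxidation to the enal, a minor by-product that is removed by chromatography.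

Step 5
Reactants: 8 2-hydroxy-3-[(2E)-4-hydroxy-3-methylbut-2-en-1-yl]-4-methoxybenzaldehyde
Product: 9 3-[(2E)-4-(tert-butyldiphenylsilyloxy)-3-methylbut-2-en-1-yl]-2-hydroxy-4-methoxybenzaldehyde
Conditions: TBDPSCl (1.05 equiv), imidazole, CH2Cl2, 0 °C
Reagents that add atoms: tert-butyl(chloro)diphenylsilane, CC(C)(C)[Si](Cl)(c1ccccc1)c1ccccc1
Why: Imidazole-mediated silylation picks the unhindered primary allylic alcohol over the chelated, doubly ortho-substituted phenol, and the tert-butyldiphenylsilyl ether is chosen because it has to survive acidic methanol (step 6), the acid catalyst (step 9) and aqueous acid (step 10).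

Step 6
Reactants: 9 3-[(2E)-4-(tert-butyldiphenylsilyloxy)-3-methylbut-2-en-1-yl]-2-hydroxy-4-methoxybenzaldehyde
Product: 10 6-[(2E)-4-(tert-butyldiphenylsilyloxy)-3-methylbut-2-en-1-yl]-2-(dimethoxymethyl)-5-methoxyphenol
Conditions: HC(OMe)3 (5 equiv), PPTS (5 mol%), MeOH, rt; then Et3N, evaporation, used crude
Reagents that add atoms: trimethyl orthoformate, COC(OC)OC; methanol, CO
Why: Acid-catalysed acetalisation pulled to completion by the orthoformate as water scavenger; in methanol any quinone methide that forms is simply returned to the acetal, and the amine quench before evaporation keeps the electron-rich hydroxy acetal from ionising, so it is carried on crude without chromatography.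

Step 7
Reactants: 11 3,4-dihydroxybenzaldehyde
Product: 12 3,4-bis(tert-butyldimethylsilyloxy)benzaldehyde
Conditions: TBSCl (2.5 equiv), imidazole, DMF, rt
Reagents that add atoms: tert-butyl(chloro)dimethylsilane, CC(C)(C)[Si](C)(C)Cl
Why: Standard silylation of both phenols; silyl ethers (not esters) are used on the catechol so that the oxygen para to the future vinyl group remains a donor and the styrene is nucleophilic enough for step 9, and so that all three protecting groups fall in one final operation.

Step 8
Reactants: 12 3,4-bis(tert-butyldimethylsilyloxy)benzaldehyde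
Product: 13 3,4-bis(tert-butyldimethylsilyloxy)styrene
Conditions: Ph3PCH3Br (1.3 equiv), KOt-Bu (1.2 equiv), THF, 0 °C → rt
Reagents that add atoms: methyltriphenylphosphonium bromide, C[P+](c1ccccc1)(c1ccccc1)c1ccccc1.[Br-]
Why: Wittig methylenation of the aryl aldehyde with the non-stabilised ylide is reliable and leaves aryl silyl ethers alone when the phosphonium salt is kept in slight excess over the base, and it avoids handling the polymerisation-prone free vinylcatechol.

Step 9
Reactants: 10 6-[(2E)-4-(tert-butyldiphenylsilyloxy)-3-methylbut-2-en-1-yl]-2-(dimethoxymethyl)-5-methoxyphenol; 13 3,4-bis(tert-butyldimethylsilyloxy)styrene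
Product: 15 (2S,4S)-2-[3,4-bis(tert-butyldimethylsilyloxy)phenyl]-8-[(2E)-4-(tert-butyldiphenylsilyloxy)-3-methylbut-2-en-1-yl]-4,7-dimethoxychromane (2,4-cis), via methoxy ortho-quinone methide 14 (not isolated)
Conditions: the appropriate enantiomer of 3,3'-bis(2,4,6-triisopropylphenyl)-1,1'-binaphthyl-2,2'-diyl hydrogen phosphate (10 mol%), 13 (2 equiv), 5 Å MS, toluene, −20 °C → 0 °C
Reagents that add atoms: none
Why: Proposed new method: the chiral acid ionises the acetal of 10 with loss of methanol to the methoxy-substituted ortho-quinone methide 14, held as a hydrogen-bonded, partly protonated (oxocarbenium-like) pair with the phosphate; the CH2 terminus of 13 adds to the methide carbon (C4) and the ring A oxygen then closes on the benzylic cation at C2, an asynchronous inverse-demand oxa-[4+2] that re-aromatises ring A. The closest known reaction types are the achiral acid-promoted union of salicylaldehyde acetals with styrenes to cis-4-alkoxy-2-arylchromans and chiral phosphoric acid-controlled cycloadditions of other ortho-quinone methides with electron-rich alkenes. Ring C is closed as an intermolecular [4+2] annulation, C3–C4 first and O1–C2 second, the second bond being a six-membered closure of oxygen on a benzylic cation. C4 is set by the face of 14 that the 3,3'-aryl groups of the bound catalyst leave open, and C2 is set relative to C4 by the endo approach of the aryl group, which gives the 2,4-cis adduct and therefore 2S when C4 is S. The step needs regioselectivity, chemoselectivity for the styrene over the trisubstituted side-chain alkene, and face selectivity: the first follows from polarity (nucleophilic CH2 to electrophilic C4, cation at C2 stabilised by the para silyloxy group), the second from the much higher nucleophilicity of the para-silyloxystyrene than of an alkene carrying an allylic oxygen, and the third rests on the catalyst alone and is the unproven part. The C7 methoxy group para to C4a stabilises 14 and lets the ionisation run at low temperature.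

Step 10
Reactants: 15 (2S,4S)-2-[3,4-bis(tert-butyldimethylsilyloxy)phenyl]-8-[(2E)-4-(tert-butyldiphenylsilyloxy)-3-methylbut-2-en-1-yl]-4,7-dimethoxychromane
Product: 16 (2S)-2-[3,4-bis(tert-butyldimethylsilyloxy)phenyl]-8-[(2E)-4-(tert-butyldiphenylsilyloxy)-3-methylbut-2-en-1-yl]-7-methoxychroman-4-ol (mixture of C4 epimers)
Conditions: PPTS (20 mol%), THF/H2O 4:1, 40 °C
Reagents that add atoms: water, O
Why: SN1 solvolysis: the C4 methyl ether ionises readily under mild acid because the cation is stabilised by the C7 methoxy group (para to C4a) and by O1 (ortho), and water in large excess captures it to give the flavan-4-ol as a mixture of C4 epimers that does not matter, while C2, the silyl ethers and the alkene are untouched.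

Step 11
Reactants: 16 (2S)-2-[3,4-bis(tert-butyldimethylsilyloxy)phenyl]-8-[(2E)-4-(tert-butyldiphenylsilyloxy)-3-methylbut-2-en-1-yl]-7-methoxychroman-4-ol
Product: 17 (2S)-2-[3,4-bis(tert-butyldimethylsilyloxy)phenyl]-8-[(2E)-4-(tert-butyldiphenylsilyloxy)-3-methylbut-2-en-1-yl]-7-methoxychroman-4-one
Conditions: MnO2 (activated, 20 equiv), CH2Cl2, rt
Reagents that add atoms: none
Why: MnO2 oxidation of a benzylic alcohol on an electron-rich ring under neutral heterogeneous conditions converts both C4 epimers into one ketone and cannot touch the protected allylic alcohol or epimerise C2.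

Step 12
Reactants: 17 (2S)-2-[3,4-bis(tert-butyldimethylsilyloxy)phenyl]-8-[(2E)-4-(tert-butyldiphenylsilyloxy)-3-methylbut-2-en-1-yl]-7-methoxychroman-4-one
Product: 18 (2S)-2-(3,4-dihydroxyphenyl)-8-[(2E)-4-hydroxy-3-methylbut-2-en-1-yl]-7-methoxy-2,3-dihydro-4H-chromen-4-one
Conditions: HF·pyridine, pyridine, THF, 0 °C → rt; work-up kept at or below pH 7
Reagents that add atoms: none
Why: Fluoride-mediated desilylation under acidic buffering removes the alkyl and both aryl silyl ethers while the phenols stay protonated, which avoids the base-induced ring opening to the chalcone that would racemise C2 of a 4'-hydroxyflavanone.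

Compound list
1 | 2-hydroxy-4-methoxybenzaldehyde | COc1ccc(C=O)c(O)c1 | starting material
2 | 2-methylbut-3-yn-2-ol | CC(C)(O)C#C | starting material
3 | 2-methylbut-3-yn-2-yl trifluoroacetate (formed in the flask, not isolated) | CC(C)(C#C)OC(=O)C(F)(F)F | intermediate
4 | 4-methoxy-2-[(2-methylbut-3-yn-2-yl)oxy]benzaldehyde | COc1ccc(C=O)c(OC(C)(C)C#C)c1 | intermediate
5 | 4-methoxy-2-[(2-methylbut-3-en-2-yl)oxy]benzaldehyde | COc1ccc(C=O)c(OC(C)(C)C=C)c1 | intermediate
6 | 4-methoxy-5-(3-methylbut-2-en-1-yl)-6-oxocyclohexa-1,3-diene-1-carbaldehyde (Claisen ortho-dienone, racemic, not isolated) | COC1=CC=C(C=O)C(=O)C1CC=C(C)C | intermediate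
7 | 2-hydroxy-4-methoxy-3-(3-methylbut-2-en-1-yl)benzaldehyde | COc1ccc(C=O)c(O)c1CC=C(C)C | intermediate
8 | 2-hydroxy-3-[(2E)-4-hydroxy-3-methylbut-2-en-1-yl]-4-methoxybenzaldehyde | COc1ccc(C=O)c(O)c1C/C=C(\C)CO | intermediate
9 | 3-[(2E)-4-(tert-butyldiphenylsilyloxy)-3-methylbut-2-en-1-yl]-2-hydroxy-4-methoxybenzaldehyde | COc1ccc(C=O)c(O)c1C/C=C(\C)CO[Si](c2ccccc2)(c3ccccc3)C(C)(C)C | intermediate
10 | 6-[(2E)-4-(tert-butyldiphenylsilyloxy)-3-methylbut-2-en-1-yl]-2-(dimethoxymethyl)-5-methoxyphenol | COc1ccc(C(OC)OC)c(O)c1C/C=C(\C)CO[Si](c2ccccc2)(c3ccccc3)C(C)(C)C | intermediate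
11 | 3,4-dihydroxybenzaldehyde | O=Cc1ccc(O)c(O)c1 | starting material
12 | 3,4-bis(tert-butyldimethylsilyloxy)benzaldehyde | O=Cc1ccc(O[Si](C)(C)C(C)(C)C)c(O[Si](C)(C)C(C)(C)C)c1 | intermediate
13 | 3,4-bis(tert-butyldimethylsilyloxy)styrene | C=Cc1ccc(O[Si](C)(C)C(C)(C)C)c(O[Si](C)(C)C(C)(C)C)c1 | intermediate
14 | 2-[(2E)-4-(tert-butyldiphenylsilyloxy)-3-methylbut-2-en-1-yl]-3-methoxy-6-(methoxymethylidene)cyclohexa-2,4-dien-1-one (ortho-quinone methide, exocyclic geometry not defined, not isolated) | COC=C1C=CC(OC)=C(C/C=C(\C)CO[Si](c2ccccc2)(c3ccccc3)C(C)(C)C)C1=O | intermediate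
15 | (2S,4S)-2-[3,4-bis(tert-butyldimethylsilyloxy)phenyl]-8-[(2E)-4-(tert-butyldiphenylsilyloxy)-3-methylbut-2-en-1-yl]-4,7-dimethoxychromane (2,4-cis) | COc1ccc2c(c1C/C=C(\C)CO[Si](c3ccccc3)(c4ccccc4)C(C)(C)C)O[C@H](c1ccc(O[Si](C)(C)C(C)(C)C)c(O[Si](C)(C)C(C)(C)C)c1)C[C@@H]2OC | intermediate
16 | (2S)-2-[3,4-bis(tert-butyldimethylsilyloxy)phenyl]-8-[(2E)-4-(tert-butyldiphenylsilyloxy)-3-methylbut-2-en-1-yl]-7-methoxychroman-4-ol (C4 epimers) | COc1ccc2c(c1C/C=C(\C)CO[Si](c3ccccc3)(c4ccccc4)C(C)(C)C)O[C@H](c1ccc(O[Si](C)(C)C(C)(C)C)c(O[Si](C)(C)C(C)(C)C)c1)CC2O | intermediate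
17 | (2S)-2-[3,4-bis(tert-butyldimethylsilyloxy)phenyl]-8-[(2E)-4-(tert-butyldiphenylsilyloxy)-3-methylbut-2-en-1-yl]-7-methoxychroman-4-one | COc1ccc2c(c1C/C=C(\C)CO[Si](c3ccccc3)(c4ccccc4)C(C)(C)C)O[C@H](c1ccc(O[Si](C)(C)C(C)(C)C)c(O[Si](C)(C)C(C)(C)C)c1)CC2=O | intermediate
18 | (2S)-2-(3,4-dihydroxyphenyl)-8-[(2E)-4-hydroxy-3-methylbut-2-en-1-yl]-7-methoxy-2,3-dihydro-4H-chromen-4-one | COc1ccc2c(c1C/C=C(\C)CO)O[C@H](c1ccc(O)c(O)c1)CC2=O | target

Total step count: 12. Longest linear sequence: 10 steps (steps 1–6 and 9–12); steps 7 and 8 form the two-step side branch to the styrene.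

Steps most likely to fail

1. Step 9 (the step that goes beyond known chemistry). The catalyst may fail to differentiate the faces of the quinone methide with a simple styrene, giving low enantiomeric purity at C2. The acid may also turn over slowly once methanol accumulates. A further hazard is that a trans adduct formed on the same quinone methide face carries the opposite C2 configuration, so the cis and trans adducts should be separated and assayed before C4 is erased. The fallback uses known chemistry only. From 10 and 13, an achiral acid (diphenyl phosphate, 5 Å MS, CH2Cl2, 0 °C) should give the racemic cis-4-methoxyflavan F1. The conditions of steps 10 and 11 then lead through the racemic flavan-4-ol F2 to the racemic silyl-protected flavanone F3. Kinetic resolution of F3 by asymmetric transfer hydrogenation (RuCl[(R,R)-TsDPEN](p-cymene), HCO2H/Et3N, EtOAc, rt, stopped near half conversion) should reduce the 2R ketone to the cis (2R,4R)-flavan-4-ol F4. By analogy with simple aryl ketones the (R,R) complex is the expected choice, to be confirmed on a small scale. The unreacted 2S ketone is compound 17, where the route is rejoined, at the cost of at most half of the material.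

2. Step 4. The oxidation may stall at partial conversion or run on to the enal, and the free phenol may interfere with the selenium reagent. The fallback sets out from 7 and changes the plan from direct hydroxylation to oxidation–reduction. Stoichiometric SeO2 (dioxane, 80 °C) drives the oxidation to the aldehyde stage and should give the dialdehyde (2E)-4-(3-formyl-2-hydroxy-6-methoxyphenyl)-2-methylbut-2-enal F5 as the single end point. The phenol is then converted into its sodium salt (NaOMe, 1 equiv), which turns the aryl aldehyde into an unreactive vinylogous carboxylate, and NaBH4 (MeOH/THF, −40 °C) reduces only the enal 1,2, returning to 8.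

3. Step 6. The hydroxy acetal may revert to the aldehyde or ionise and oligomerise through the quinone methide during concentration. The fallback sets out from 9 and frees the phenol last, under base. Acetylation (Ac2O, pyridine, DMAP, CH2Cl2) should give 2-[(2E)-4-(tert-butyldiphenylsilyloxy)-3-methylbut-2-en-1-yl]-6-formyl-3-methoxyphenyl acetate F6, whose aldehyde is no longer chelated. Acetalisation (HC(OMe)3, PPTS, MeOH, rt) should then give 2-[(2E)-4-(tert-butyldiphenylsilyloxy)-3-methylbut-2-en-1-yl]-6-(dimethoxymethyl)-3-methoxyphenyl acetate F7, which has no free phenol and can be purified on Et3N-treated silica. Methanolysis of the aryl acetate (K2CO3 cat., MeOH, 0 °C, neutral buffered work-up) releases the phenol under conditions in which the acetal cannot ionise and gives 10, taken directly into step 9.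

Further compounds
F1 | step 9 | racemic 2,4-cis-2-[3,4-bis(tert-butyldimethylsilyloxy)phenyl]-8-[(2E)-4-(tert-butyldiphenylsilyloxy)-3-methylbut-2-en-1-yl]-4,7-dimethoxychromane | COc1ccc2c(c1C/C=C(\C)CO[Si](c3ccccc3)(c4ccccc4)C(C)(C)C)OC(c1ccc(O[Si](C)(C)C(C)(C)C)c(O[Si](C)(C)C(C)(C)C)c1)CC2OC
F2 | step 9 | racemic 2-[3,4-bis(tert-butyldimethylsilyloxy)phenyl]-8-[(2E)-4-(tert-butyldiphenylsilyloxy)-3-methylbut-2-en-1-yl]-7-methoxychroman-4-ol (C4 epimers) | COc1ccc2c(c1C/C=C(\C)CO[Si](c3ccccc3)(c4ccccc4)C(C)(C)C)OC(c1ccc(O[Si](C)(C)C(C)(C)C)c(O[Si](C)(C)C(C)(C)C)c1)CC2O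
F3 | step 9 | racemic 2-[3,4-bis(tert-butyldimethylsilyloxy)phenyl]-8-[(2E)-4-(tert-butyldiphenylsilyloxy)-3-methylbut-2-en-1-yl]-7-methoxychroman-4-one | COc1ccc2c(c1C/C=C(\C)CO[Si](c3ccccc3)(c4ccccc4)C(C)(C)C)OC(c1ccc(O[Si](C)(C)C(C)(C)C)c(O[Si](C)(C)C(C)(C)C)c1)CC2=O
F4 | step 9 | (2R,4R)-2-[3,4-bis(tert-butyldimethylsilyloxy)phenyl]-8-[(2E)-4-(tert-butyldiphenylsilyloxy)-3-methylbut-2-en-1-yl]-7-methoxychroman-4-ol (2,4-cis) | COc1ccc2c(c1C/C=C(\C)CO[Si](c3ccccc3)(c4ccccc4)C(C)(C)C)O[C@@H](c1ccc(O[Si](C)(C)C(C)(C)C)c(O[Si](C)(C)C(C)(C)C)c1)C[C@H]2O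
F5 | step 4 | (2E)-4-(3-formyl-2-hydroxy-6-methoxyphenyl)-2-methylbut-2-enal | COc1ccc(C=O)c(O)c1C/C=C(\C)C=O
F6 | step 6 | 2-[(2E)-4-(tert-butyldiphenylsilyloxy)-3-methylbut-2-en-1-yl]-6-formyl-3-methoxyphenyl acetate | COc1ccc(C=O)c(OC(C)=O)c1C/C=C(\C)CO[Si](c2ccccc2)(c3ccccc3)C(C)(C)C
F7 | step 6 | 2-[(2E)-4-(tert-butyldiphenylsilyloxy)-3-methylbut-2-en-1-yl]-6-(dimethoxymethyl)-3-methoxyphenyl acetate | COc1ccc(C(OC)OC)c(OC(C)=O)c1C/C=C(\C)CO[Si](c2ccccc2)(c3ccccc3)C(C)(C)C
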